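**Plan**

- Enabling feature: ring B (the enolised cyclohexanetrione ring) carries an isobutyryl group on its quaternary carbon. The C=O and CMe2 carbons of that group are read as a former two-carbon bridge from the quaternary carbon to the ring carbonyl carbon para to it (the one between the C-methyl and C-CH2Ar carbons), so ring B is a retro-aldol-opened bicyclo[2.2.2]octadienone.
- Cuts, in retrosynthetic order: (a) the bond from ring B to the bridging CH2, giving the ring B trione and a Mannich base of ring A; (b) in reverse, the aldol bond CMe2–C(ring carbonyl) is re-formed to give the bicycle; (c) the two (4+2) bonds C(prenyl)–C(OEt) and C(OSi)–C(Me), giving a filicinic-acid dienone and 1-ethoxypropyne.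
- Forward order: phloroglucinol is acylated, gem-dimethylated (first ring, dearomatised), deacylated, O-methylated, C-prenylated and O-silylated to the dienone. The (4+2) addition closes the second six-membered ring. Fluoride-triggered retro-aldol opens the gem-dimethyl ring and leaves ring B. Both enol ethers are cleaved, and ring A (from the same acylphloroglucinol) is attached through its Mannich base.
- Stereochemistry: the single stereocentre of the target derives from the prenyl-bearing bridgehead of the cycloadduct, set by a chiral oxazaborolidinium cation; it is quaternary and cannot epimerise afterwards.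

Key step: step 7

Remark: enolised triketones are written as one tautomer each; the sense of induction of the boron catalyst on this dienone cannot be predicted with certainty, so the (S)-catalyst is written and its antipode is to be used if it favours the other face.

**Route**

Step 1
Reactants: 1 phloroglucinol; 2 isobutyryl chloride
Product: 3 2-methyl-1-(2,4,6-trihydroxyphenyl)propan-1-one
Conditions: AlCl3 (3.5 equiv), PhNO2, 25 → 65 °C; then 1 M aq. HCl
Reagents that add atoms: none
Why: Friedel–Crafts C-acylation of the very electron-rich triol, which should stop at the monoketone because the acyl group deactivates the ring.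

Step 2
Reactants: 3 2-methyl-1-(2,4,6-trihydroxyphenyl)propan-1-one; 4 iodomethane
Product: 6 3,5-dihydroxy-4,4-dimethyl-2-(2-methylpropanoyl)cyclohexa-2,5-dien-1-one, via C-monomethyl ketone 5 (not isolated)
Conditions: NaOMe (3 equiv), MeOH, 0 → 23 °C; MeI (2.2 equiv in all); then 1 M aq. HCl
Reagents that add atoms: iodomethane (second equivalent), CI
Why: Alkylative dearomatisation of an acylphloroglucinol: the phenolate is C-methylated at a free ring carbon, the methyl-bearing carbon of 5 is then the most nucleophilic position, so the second equivalent of iodomethane should enter there and give the gem-dimethyl triketone, while limiting MeI to about two equivalents holds back further methylation.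

Step 3
Reactants: 6 3,5-dihydroxy-4,4-dimethyl-2-(2-methylpropanoyl)cyclohexa-2,5-dien-1-one
Product: 7 3,5-dihydroxy-4,4-dimethylcyclohexa-2,5-dien-1-one (filicinic acid)
Conditions: 6 M aq. HCl, 1,4-dioxane, 100 °C
Reagents that add atoms: none
Why: Acid-catalysed retro-Claisen deacylation of a β-triketone, the classical way from acylfilicinic acids to filicinic acid.

Step 4
Reactants: 7 3,5-dihydroxy-4,4-dimethylcyclohexa-2,5-dien-1-one
Product: 8 5-hydroxy-3-methoxy-6,6-dimethylcyclohexa-2,4-dien-1-one
Conditions: MeOH, p-TsOH·H2O (5 mol %), 3 Å molecular sieves, 23 °C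
Reagents that add atoms: methanol, CO
Why: Fischer-type enol etherification of a vinylogous acid: methanol should add to the protonated trione at the one carbonyl carbon that is not next to the quaternary carbon (para to CMe2), so the ether forms there and the product keeps its symmetry.

Step 5
Reactants: 8 5-hydroxy-3-methoxy-6,6-dimethylcyclohexa-2,4-dien-1-one; 9 prenyl bromide
Product: 10 5-hydroxy-3-methoxy-6,6-dimethyl-2-(3-methylbut-2-en-1-yl)cyclohexa-2,4-dien-1-one
Conditions: KOH (1.05 equiv), H2O, 0 → 23 °C; then 1 M aq. HCl to pH 3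
Reagents that add atoms: none
Why: C-alkylation of a cyclic β-dicarbonyl anion by an allylic bromide in water, where hydrogen bonding to oxygen favours attack through carbon; the two nucleophilic CH positions of the anion of 8 are equivalent by symmetry, so only one mono-prenyl compound can form.

Step 6
Reactants: 10 5-hydroxy-3-methoxy-6,6-dimethyl-2-(3-methylbut-2-en-1-yl)cyclohexa-2,4-dien-1-one
Product: 11 5-[tert-butyl(dimethyl)silyl]oxy-3-methoxy-6,6-dimethyl-2-(3-methylbut-2-en-1-yl)cyclohexa-2,4-dien-1-one
Conditions: t-BuMe2SiCl (1.2 equiv), imidazole (2 equiv), CH2Cl2, 0 °C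
Reagents that add atoms: tert-butyldimethylsilyl chloride, CC(C)(C)[Si](C)(C)Cl
Why: O-silylation of the remaining vinylogous acid should take the less hindered oxygen (flanked by CH and CMe2, not by the prenyl carbon and CMe2), which fixes the linear 2,4-dienone with the free carbonyl at C1 between C2 (prenyl) and C6 (CMe2).

Step 7
Reactants: 11 5-[tert-butyl(dimethyl)silyl]oxy-3-methoxy-6,6-dimethyl-2-(3-methylbut-2-en-1-yl)cyclohexa-2,4-dien-1-one; 12 1-ethoxyprop-1-yne
Product: 13 (1R,4R)-4-[tert-butyl(dimethyl)silyl]oxy-6-ethoxy-7-methoxy-3,3,5-trimethyl-1-(3-methylbut-2-en-1-yl)bicyclo[2.2.2]octa-5,7-dien-2-one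
Conditions: (S)-3,3-diphenyl-1-(2-methylphenyl)tetrahydro-1H,3H-pyrrolo[1,2-c][1,3,2]oxazaborole·HN(SO2CF3)2 (20 mol %), 12 (2 equiv, slow addition), CH2Cl2, 4 Å molecular sieves, −78 °C; Et3N quench at −78 °C
Reagents that add atoms: none
Why: Proposed new method: the boron cation binds the only free carbonyl (C1) of 11 and makes the ring a 2,4,6-trioxygenated cyclohexadienyl cation; the methyl-bearing carbon of the ynol ether attacks its silyloxy-bearing terminus C5 (vinylogous 1,6-addition), and the ketene-oxonium carbon so formed is captured by the boron dienolate carbon C2, which releases the catalyst. The closest known reaction types are the inverse-demand Diels–Alder additions of cyclohexa-2,4-dienones (masked ortho-benzoquinones) to electron-rich π-partners and the Lewis-acid-promoted Ficini additions of ynamines and ynol ethers to enones, here extended from (2+2) to (4+2) and to a chiral oxazaborolidinium. The one new ring, six-membered (C2 to C5 of the dienone plus both alkyne carbons), closes in a stepwise (4+2) sense, the second bond by 6-exo-dig collapse of the zwitterion. C1 and C4 of 13 are created together: the alkyne must bridge C5 and C2 on one face, so a single facial choice fixes both, and that choice is made by the aryl groups of the prolinol-derived cation shielding one face of the bound, otherwise achiral dienone (catalyst control). The step needs 1,6- over 1,4-regioselectivity and the stated orientation of the alkyne: the push-pull dienone is electrophilic at C5 and nucleophilic at C2, the ynol ether is nucleophilic at its methyl-bearing carbon, attack at the alternative acceptor C3 would end in a strained cyclobutene that can reopen, and −78 °C keeps 13 from extruding dimethylketene.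

Step 8
Reactants: 13 (1R,4R)-4-[tert-butyl(dimethyl)silyl]oxy-6-ethoxy-7-methoxy-3,3,5-trimethyl-1-(3-methylbut-2-en-1-yl)bicyclo[2.2.2]octa-5,7-dien-2-one
Product: 16 (4R)-3-ethoxy-5-methoxy-2-methyl-4-(3-methylbut-2-en-1-yl)-4-(2-methylpropanoyl)cyclohexa-2,5-dien-1-one, via bridgehead alkoxide 14 (not isolated), via ketone enolate 15 (not isolated)
Conditions: Bu4NF·3H2O (1.2 equiv), THF, −20 → 0 °C; AcOH (1.5 equiv), then pH 7 buffer
Reagents that add atoms: none
Why: Fluoride desilylation followed by retro-aldol fragmentation: alkoxide 14 at C4 is the aldolate of the C2 ketone through C3, the other two bridges are enol ethers and cannot leave, so only the C3–C4 bond should break, driven by strain release and by the doubly vinylogous ester that forms; the water of the reagent protonates enolate 15 before it can lose dimethylketene, and the quaternary stereocentre is not touched.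

Step 9
Reactants: 16 (4R)-3-ethoxy-5-methoxy-2-methyl-4-(3-methylbut-2-en-1-yl)-4-(2-methylpropanoyl)cyclohexa-2,5-dien-1-one
Product: 19 (4R)-3,5-dihydroxy-2-methyl-4-(3-methylbut-2-en-1-yl)-4-(2-methylpropanoyl)cyclohexa-2,5-dien-1-one, via monosilyl dienol ether 17 (not isolated), via bissilyl dienol ether 18 (not isolated)
Conditions: Me3SiI (3 equiv), 2,6-di-tert-butyl-4-methylpyridine (0.5 equiv), CH2Cl2, 0 → 23 °C, dark; MeOH, then aq. Na2S2O3/NaH2PO4
Reagents that add atoms: none
Why: Jung–Olah dealkylation: Me3SiI silylates the dienone oxygen and iodide removes methyl and then ethyl by SN2 at the alkyl carbon, not at the hindered ring carbons; each cleavage leaves a neutral silyl dienol ether that can be activated again, so both enol ethers should fall without aqueous acid or heat, while the hindered base keeps HI from the prenyl double bond.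

Step 10
Reactants: 3 2-methyl-1-(2,4,6-trihydroxyphenyl)propan-1-one; 9 prenyl bromide
Product: 20 2-methyl-1-[2,4,6-trihydroxy-3-(3-methylbut-2-en-1-yl)phenyl]propan-1-one
Conditions: KOH (1.05 equiv), H2O, 0 → 23 °C; then 1 M aq. HCl
Reagents that add atoms: none
Why: C-prenylation of the acylphloroglucinol phenolate in water (the reaction type of step 5) at one of its two equivalent free ring carbons.

Step 11
Reactants: 20 2-methyl-1-[2,4,6-trihydroxy-3-(3-methylbut-2-en-1-yl)phenyl]propan-1-one
Product: 21 1-[3-[(dimethylamino)methyl]-2,4,6-trihydroxy-5-(3-methylbut-2-en-1-yl)phenyl]-2-methylpropan-1-one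
Conditions: CH2=NMe2+ I− (1.1 equiv), Et3N (1.1 equiv), CH2Cl2, 0 → 23 °C
Reagents that add atoms: N,N-dimethylmethaniminium iodide (Eschenmoser salt), C=[N+](C)C.[I-]
Why: Phenolic Mannich reaction, which can only take the single free aromatic CH of 20.

Step 12
Reactants: 19 (4R)-3,5-dihydroxy-2-methyl-4-(3-methylbut-2-en-1-yl)-4-(2-methylpropanoyl)cyclohexa-2,5-dien-1-one; 21 1-[3-[(dimethylamino)methyl]-2,4,6-trihydroxy-5-(3-methylbut-2-en-1-yl)phenyl]-2-methylpropan-1-one
Product: 23 (4S)-3,5-dihydroxy-6-methyl-4-(3-methylbut-2-en-1-yl)-4-(2-methylpropanoyl)-2-[[2,4,6-trihydroxy-3-(3-methylbut-2-en-1-yl)-5-(2-methylpropanoyl)phenyl]methyl]cyclohexa-2,5-dien-1-one, via ortho-quinone methide 22 (not isolated)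
Conditions: 21 (1.2 equiv), 1,4-dioxane, 70 °C, argon
Reagents that add atoms: none
Why: Mannich-base alkylation, a known route to unsymmetrical methylene-bridged acylphloroglucinols: the acidic trione 19 protonates the benzylic amine, dimethylamine leaves to give quinone methide 22, and the enolate of 19 adds through its unsubstituted ring carbon (the methyl-bearing carbon would give a non-enolisable, reversible adduct); the stereocentre is untouched, and its descriptor changes from R to S only because the CIP ranking of the two enol carbons inverts once the CH2Ar group is attached.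

**Compound list**

1 | phloroglucinol (benzene-1,3,5-triol) | Oc1cc(O)cc(O)c1 | starting material
2 | isobutyryl chloride (2-methylpropanoyl chloride) | CC(C)C(Cl)=O | starting material
3 | 2-methyl-1-(2,4,6-trihydroxyphenyl)propan-1-one (phlorisobutyrophenone) | CC(C)C(=O)c1c(O)cc(O)cc1O | intermediate
4 | iodomethane | CI | starting material
5 | 2-methyl-1-(2,4,6-trihydroxy-3-methylphenyl)propan-1-one (formed in the flask) | CC(C)C(=O)c1c(O)cc(O)c(C)c1O | intermediate
6 | 3,5-dihydroxy-4,4-dimethyl-2-(2-methylpropanoyl)cyclohexa-2,5-dien-1-one (isobutyrylfilicinic acid) | CC(C)C(=O)C1=C(O)C(C)(C)C(O)=CC1=O | intermediate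
7 | 3,5-dihydroxy-4,4-dimethylcyclohexa-2,5-dien-1-one (filicinic acid) | CC1(C)C(O)=CC(=O)C=C1O | intermediate
8 | 5-hydroxy-3-methoxy-6,6-dimethylcyclohexa-2,4-dien-1-one | COC1=CC(=O)C(C)(C)C(O)=C1 | intermediate
9 | prenyl bromide (1-bromo-3-methylbut-2-ene) | CC(C)=CCBr | starting material
10 | 5-hydroxy-3-methoxy-6,6-dimethyl-2-(3-methylbut-2-en-1-yl)cyclohexa-2,4-dien-1-one | COC1=C(CC=C(C)C)C(=O)C(C)(C)C(O)=C1 | intermediate
11 | 5-[tert-butyl(dimethyl)silyl]oxy-3-methoxy-6,6-dimethyl-2-(3-methylbut-2-en-1-yl)cyclohexa-2,4-dien-1-one | CC(C)=CCC1=C(OC)C=C(O[Si](C)(C)C(C)(C)C)C(C)(C)C1=O | intermediate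
12 | 1-ethoxyprop-1-yne | CC#COCC | starting material
13 | (1R,4R)-4-[tert-butyl(dimethyl)silyl]oxy-6-ethoxy-7-methoxy-3,3,5-trimethyl-1-(3-methylbut-2-en-1-yl)bicyclo[2.2.2]octa-5,7-dien-2-one | CC(C)=CC[C@@]12C(=O)C(C)(C)[C@@](O[Si](C)(C)C(C)(C)C)(C=C1OC)C(C)=C2OCC | intermediate
14 | tetrabutylammonium bridgehead alkoxide of 13, silyl group removed, both bridgeheads as in 13 (formed in the flask) | CC(C)=CC[C@@]12C(=O)C(C)(C)[C@@]([O-])(C=C1OC)C(C)=C2OCC.CCCC[N+](CCCC)(CCCC)CCCC | intermediate
15 | tetrabutylammonium enolate of 16 (enolate of the isobutyryl group, quaternary carbon as in 16; formed in the flask) | CC(C)=CC[C@@]1(C([O-])=C(C)C)C(OC)=CC(=O)C(C)=C1OCC.CCCC[N+](CCCC)(CCCC)CCCC | intermediate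
16 | (4R)-3-ethoxy-5-methoxy-2-methyl-4-(3-methylbut-2-en-1-yl)-4-(2-methylpropanoyl)cyclohexa-2,5-dien-1-one | CC(C)=CC[C@@]1(C(=O)C(C)C)C(OC)=CC(=O)C(C)=C1OCC | intermediate
17 | 5-ethoxy-4-methyl-6-(3-methylbut-2-en-1-yl)-6-(2-methylpropanoyl)-3-(trimethylsilyloxy)cyclohexa-2,4-dien-1-one, quaternary carbon as in 16 (formed in the flask) | CC(C)=CC[C@@]1(C(=O)C(C)C)C(=O)C=C(O[Si](C)(C)C)C(C)=C1OCC | intermediate
18 | 2-methyl-6-(3-methylbut-2-en-1-yl)-6-(2-methylpropanoyl)-3,5-bis(trimethylsilyloxy)cyclohexa-2,4-dien-1-one, quaternary carbon as in 16 (formed in the flask) | CC(C)=CC[C@@]1(C(=O)C(C)C)C(O[Si](C)(C)C)=CC(O[Si](C)(C)C)=C(C)C1=O | intermediate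
19 | (4R)-3,5-dihydroxy-2-methyl-4-(3-methylbut-2-en-1-yl)-4-(2-methylpropanoyl)cyclohexa-2,5-dien-1-one (ring B trione) | CC(C)=CC[C@@]1(C(=O)C(C)C)C(O)=CC(=O)C(C)=C1O | intermediate
20 | 2-methyl-1-[2,4,6-trihydroxy-3-(3-methylbut-2-en-1-yl)phenyl]propan-1-one | CC(C)=CCc1c(O)cc(O)c(C(=O)C(C)C)c1O | intermediate
21 | 1-[3-[(dimethylamino)methyl]-2,4,6-trihydroxy-5-(3-methylbut-2-en-1-yl)phenyl]-2-methylpropan-1-one | CC(C)=CCc1c(O)c(CN(C)C)c(O)c(C(=O)C(C)C)c1O | intermediate
22 | ortho-quinone methide from 21 by loss of dimethylamine: 3,5-dihydroxy-6-methylidene-2-(3-methylbut-2-en-1-yl)-4-(2-methylpropanoyl)cyclohexa-2,4-dien-1-one (formed in the flask) | C=C1C(=O)C(CC=C(C)C)=C(O)C(C(=O)C(C)C)=C1O | intermediate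
23 | (4S)-3,5-dihydroxy-6-methyl-4-(3-methylbut-2-en-1-yl)-4-(2-methylpropanoyl)-2-[[2,4,6-trihydroxy-3-(3-methylbut-2-en-1-yl)-5-(2-methylpropanoyl)phenyl]methyl]cyclohexa-2,5-dien-1-one (CNP0191741.1) | CC(C)=CCc1c(O)c(CC2=C(O)[C@@](CC=C(C)C)(C(=O)C(C)C)C(O)=C(C)C2=O)c(O)c(C(=O)C(C)C)c1O | target

**Summary**

Total step count: 12. Longest linear sequence: 10 steps (steps 1 to 9, then step 12); steps 10 and 11 form the ring A branch from intermediate 3.

Steps most likely to fail:

1. Step 7 (proposed new method). The ynol ether may add 1,4 at C3 and close to a cyclobutene (Ficini mode) instead of 1,6 at C5. The bulky boron cation may also bind the doubly flanked carbonyl poorly, giving low conversion or weak facial discrimination. The fallback uses known chemistry, sets out from 2 and 9, and rejoins the route at 19. Commercial 2,4-dimethoxytoluene is lithiated between its methoxy groups (n-BuLi, TMEDA, THF, 0 °C) and acylated by inverse addition to 2 at −78 °C to give 1-(2,6-dimethoxy-3-methylphenyl)-2-methylpropan-1-one F1. Birch reductive alkylation (K, NH3/THF, t-BuOH 1 equiv, −78 °C; LiBr; then 9) should give 1-[2,6-dimethoxy-3-methyl-1-(3-methylbut-2-en-1-yl)cyclohexa-2,5-dien-1-yl]-2-methylpropan-1-one F2. Oxidation of its doubly allylic CH2 (pyridinium dichromate (C5H5NH)2Cr2O7, t-BuOOH, benzene, 23 °C) should give racemic 3,5-dimethoxy-2-methyl-4-(3-methylbut-2-en-1-yl)-4-(2-methylpropanoyl)cyclohexa-2,5-dien-1-one F3, the dimethyl analogue of 16. Preparative HPLC on a chiral stationary phase would deliver the (4R)-enantiomer F4. The conditions of step 9 then remove both methyl groups, through the methoxy analogue of 17, monosilyl dienol ether F5, and through 18, to give 19.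

2. Step 8. Enolate 15 (or, thermally, bicycle 13) may expel dimethylketene and aromatise to a phenol, and hydroxide from the wet fluoride may deacylate 16. The fallback sets out from 13 and rejoins at 16; it separates desilylation from fragmentation. Buffered fluoride (Bu4NF/AcOH 1:1, THF, 0 → 23 °C) should give the neutral bridgehead alcohol (1R,4R)-6-ethoxy-4-hydroxy-7-methoxy-3,3,5-trimethyl-1-(3-methylbut-2-en-1-yl)bicyclo[2.2.2]octa-5,7-dien-2-one F6. Catalytic DBU in CH2Cl2 with i-PrOH at −20 °C would then effect the retro-aldol under general-base catalysis, so that the enolate is protonated as it forms and no stoichiometric alkoxide, hydroxide or fluoride meets the product.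

3. Step 9. Adventitious HI may add to or cyclise the prenyl group, cleavage of the hindered ethyl ether may stall, or the acyl group may be lost with aromatisation under the Lewis acidic conditions. The fallback sets out from 16 and rejoins at 19; it replaces dealkylation at the alkyl carbon by alkoxy exchange at the ring carbon followed by metal-catalysed deallylation. Acid-catalysed transetherification (allyl alcohol as solvent, camphorsulfonic acid 10 mol %, 50 °C) should give (4R)-2-methyl-4-(3-methylbut-2-en-1-yl)-4-(2-methylpropanoyl)-3,5-bis(prop-2-en-1-yloxy)cyclohexa-2,5-dien-1-one F7. Pd(PPh3)4 (zerovalent palladium, 5 mol %) with morpholine in THF at 23 °C would then remove both allyl groups under neutral conditions that tolerate the prenyl group and the vinylogous acid.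

Further compounds
F1 | step 7 | 1-(2,6-dimethoxy-3-methylphenyl)-2-methylpropan-1-one | CC(C)C(=O)c1c(OC)ccc(C)c1OC
F2 | step 7 | 1-[2,6-dimethoxy-3-methyl-1-(3-methylbut-2-en-1-yl)cyclohexa-2,5-dien-1-yl]-2-methylpropan-1-one (racemic) | CC(C)=CCC1(C(=O)C(C)C)C(OC)=CCC(C)=C1OC
F3 | step 7 | racemic 3,5-dimethoxy-2-methyl-4-(3-methylbut-2-en-1-yl)-4-(2-methylpropanoyl)cyclohexa-2,5-dien-1-one | CC(C)=CCC1(C(=O)C(C)C)C(OC)=CC(=O)C(C)=C1OC
F4 | step 7 | (4R)-3,5-dimethoxy-2-methyl-4-(3-methylbut-2-en-1-yl)-4-(2-methylpropanoyl)cyclohexa-2,5-dien-1-one | CC(C)=CC[C@@]1(C(=O)C(C)C)C(OC)=CC(=O)C(C)=C1OC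
F5 | step 7 | 5-methoxy-4-methyl-6-(3-methylbut-2-en-1-yl)-6-(2-methylpropanoyl)-3-(trimethylsilyloxy)cyclohexa-2,4-dien-1-one, quaternary carbon as in F4 | CC(C)=CC[C@@]1(C(=O)C(C)C)C(=O)C=C(O[Si](C)(C)C)C(C)=C1OC
F6 | step 8 | (1R,4R)-6-ethoxy-4-hydroxy-7-methoxy-3,3,5-trimethyl-1-(3-methylbut-2-en-1-yl)bicyclo[2.2.2]octa-5,7-dien-2-one | CC(C)=CC[C@@]12C(=O)C(C)(C)[C@@](O)(C=C1OC)C(C)=C2OCC
F7 | step 9 | (4R)-2-methyl-4-(3-methylbut-2-en-1-yl)-4-(2-methylpropanoyl)-3,5-bis(prop-2-en-1-yloxy)cyclohexa-2,5-dien-1-one | CC(C)=CC[C@@]1(C(=O)C(C)C)C(OCC=C)=CC(=O)C(C)=C1OCC=C
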